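## Structural features

The target is a monocyclic 1,2-dioxane (ring atoms O1, O2, C3, C4, C5, C6). C3 carries the acetic acid arm (C2, C1), C4 an ethyl group, and the fully substituted C6 an ethyl group and a branched chain C7–C14 with an ethyl group on C8 and a methyl group on C10. There are five stereocentres: C3 and C4 are neighbours on the ring, C6 is 1,3 to C4 across C5, and C8 and C10 lie in the chain, insulated from the ring by C7 and from each other by C9. On the ring the acetic acid arm, the C4 ethyl and the C6 ethyl group share one face and the long chain takes the other (3S,4S,6S); in the chain the C8 ethyl and C10 methyl groups are 1,3-syn (8S,10S). Fragile points are the O–O bond (phosphines, hydrides, low-valent metals, warm organometallics, hydrogenation catalysts), the C3–H next to the peroxide under strong base, and the β-peroxy carbonyl array C1–C3, which loses the peroxide by retro-oxa-Michael reaction under base while C1 is an aldehyde or ester. The real difficulty is twofold. The C6–O bond must be made with control although the two methylene arms of C6 (C5 leading to the C4 ethyl centre, C7 leading to the C8 ethyl centre) are near mirror images of each other. C8 and C10 have no neighbouring functional group through which a substrate could direct their formation. The key step exploits the all-alkyl triad C8–C9–C10: each of these carbons can carry boron in turn, so C9–C10 and C8–C9 are made by two 1,2-shifts from boron and C8 is set by a chiral reagent alone.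

## Logic of the disconnections

**30 to 27 (through 29 and 28).** The terminal carbon of the C6 ethyl group is removed: the ethyl group is traced to a vinyl group and the vinyl C=C is cut back to a formyl and then a hydroxymethyl group on C6. The reason is that a hydroxymethyl group on C6 is exactly what rear-side opening of a terminal epoxide at its tertiary carbon leaves behind. The gain is a handle that explains the C6–O bond. The demand is an oxidation, a methylenation and an alkene reduction that all spare the O–O bond and the free acid.

**27 to 25 (through 26).** C1 is traced to the inner carbon of a terminal alkene, one extra carbon being cut off. An allyl group is an acid equivalent that needs no protecting group and puts no carbonyl β to C3 while the C3–O bond is being made. The demand is that the alkene is cleaved before the C6 vinyl group exists, because the final reduction could not tell two terminal alkenes apart.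

**25 to 24.** The ring bond O2–C3 is cut, giving an open chain with a hydroperoxide on C6 and a sulfonate on C3. Closing this bond intramolecularly makes the hindered secondary C–O bond a 6-exo displacement. The demand is a leaving group on C3 of the configuration opposite to the target, and a base that ionises only the hydroperoxide.

**24 to 23.** The bond O1–C6 is cut and the C6 oxygen is reconnected as a terminal 2,2-disubstituted epoxide. The gain is that the peroxy stereocentre becomes an epoxide stereocentre, which a reagent can set. The demand is regioselective attack of hydrogen peroxide at the tertiary carbon with inversion.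

**23 to 20 (through 22 and 21).** The bond C2–C3 is cut to an aldehyde at C3 and an allyl nucleophile. A chiral allylborane sets C3 independently of C4. The demand is conditions mild enough for a γ,δ-epoxy alcohol, which cyclises under acid.

**20 to 14 and 17 (through 19 and 18).** The bond C4–C5 is cut to a chiral four-carbon enolate and an epoxy triflate. This splits the molecule into the complete side chain with C6 and a small acyl unit, and sets C4 by auxiliary control. The demand is displacement at the triflate carbon, not at the oxirane.

**14 to 13.** The epoxide oxygen is removed to leave a 2-substituted allylic alcohol. This is the one stage at which the two faces at C6 can be told apart by a reagent, because the hydroxymethyl arm (future C5) is chemically different from C7. The demand is the correct tartrate enantiomer.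

**13 to 11 and 12.** The bond C6–C7 is cut to a primary alkyl boronate and a bromoalkene. The gain is that the boron atom left by the chain-building steps is used directly for C–C coupling. The demand is transmetalation of a β-branched primary boronate faster than its decomposition.

**11 to 10 and 8.** The bond C7–C8 is cut as a methylene insertion into the C8–B bond. The migration must retain the configuration at C8.

**10 to 7, 8 and 5 (through 9).** The bonds C8–C9 and C9–C10 are cut. Each is a boron-to-carbon shift, one with an achiral methylene carbenoid and one with a chiral lithiated ester. This reduces the two remote stereocentres to a single secondary boronate plus two small reagents. The demand is two clean single insertions without isolation and full reagent control at C8.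

**7 to 6 and 3.** The bond C10–C11 is cut in the same way. C10 and its methyl group come from a lithiated ethyl ester and the butyl group from the boronate. The demand is high enantioselectivity in the deprotonation.

**3, 5 and 17 to 1, 2, 4, 15 and 16.** Two ester C–O bonds and one imide C–N bond are cut. These are routine acylations of commercial materials.

## Other disconnections considered

**Alternative 1:** The cut is C4–C5 and C7–C8, with C3 to C9 folded into a seven-membered ring. In the forward sense the oxyallyl cation released from 3-bromo-2-methoxyprop-1-ene A3 by AgOCOCF3 would add across the termini of (3E,5E)-octa-3,5-diene A2 to give the meso ketone cis-3,6-diethylcyclohept-4-en-1-one A1.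

- In its favour: two C–C bonds form in one step from very cheap materials. The diene geometry translates directly into the required relationship between the C4 and C8 ethyl groups without any chiral reagent. The carbonyl of A1 sits at C6, ready for the quaternary centre. On these points it is better than the chosen plan, which sets C4 and C8 in separate operations.
- Against it: open-chain dienes substituted at both termini would be expected to be reluctant partners for a simple oxyallyl cation. A1 is achiral, so a later desymmetrising step must distinguish the C3 end from the C9 end. C10 is not addressed at all and would need its own asymmetric step after ring cleavage. The C6–O bond would still have to be made between two look-alike arms.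
- Comparison: A1 covers the stretch C3–C9 and the chosen key step the stretch C8–C10. A1 relies on substrate geometry and the chosen step on reagent control at each centre. The peroxide end-game would be the same in both, so they are equal there. After desymmetrisation, ring cleavage and a separate route to C10, the count would probably not fall below that of the chosen plan.

**Alternative 2:** The cut is the ring bond O1–C6. In the forward sense the secondary hydroperoxide of the epoxide A5 (tert-butyl{[(3S,4S)-4-ethyl-5-{(2R)-2-[(2S,4S)-2-ethyl-4-methyloctyl]oxiran-2-yl}-3-hydroperoxypentyl]oxy}diphenylsilane) would open the oxirane at its tertiary carbon under mild acid, giving the hydroxymethyl dioxane A4.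

- In its favour: the tertiary C–O bond would form intramolecularly, 6-exo, with stereospecific inversion and without base. That is more secure at C6 than the intermolecular perhydrolysis of the chosen route, and is the better solution on that point.
- Against it: A5 needs a secondary hydroperoxide of defined configuration at C3. That would have to come from an intermolecular displacement at a β-branched secondary carbon, where elimination is expected to compete strongly. C1 must also travel as a silyl ether, which costs a protection, a deprotection and a two-stage oxidation.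
- Comparison: both plans form the same two ring C–O bonds from the same epoxide, in opposite order. The chosen plan makes the easy tertiary bond intermolecularly and the difficult secondary bond intramolecularly. Both leave a hydroxymethyl group on C6 to be turned into ethyl, so they are equal there. This alternative does not address C8 and C10 and could take its side chain from the chosen key step, so the two are complementary; it is kept as the fallback for the ring closure.

**Alternative 3:** The cut is both ring C–O bonds at once. In the forward sense singlet oxygen would add across C3 and C6 of the diene (5S)-5-ethyl-1-[(2S,4S)-2-ethyl-4-methyloctyl]cyclohexa-1,3-diene A7, anti to the C4 ethyl group, to give the bicyclic endoperoxide A6.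

- In its favour: both C–O bonds and the O–O bond come from dioxygen in one step, with no hydrogen peroxide and no leaving groups. The suprafacial addition ties the configurations of C3 and C6 together. On atom economy and on steps to the peroxide ring it is better than the chosen plan.
- Against it: facial control would rest on a single ethyl group. Ene reaction at the allylic hydrogens and aromatisation of the diene would be expected to compete. The etheno bridge of A6 must then be cleaved to two α-peroxy formyl groups that have to be told apart and each extended by one carbon; the one on C3 has an α-hydrogen and is prone to base-induced peroxide cleavage. Enantiopure A7 also needs its own synthesis.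
- Comparison: C6 would be set by substrate control here and by a tartrate-controlled epoxide in the chosen plan. The step saving at the ring would probably be spent on differentiating the two aldehydes. The side chain problem is identical, so the chosen key step would serve this route equally well.

Key step: step 4

**Remarks and assumptions**

- Numbering: C1 is the carboxyl carbon, C3–C6 are the ring carbons, C7–C14 the chain. Structure check: the target is (3S,4S,6S) with a (2S,4S) side chain (C8 S, C10 S). The methyl-bearing centre keeps its geometry throughout, but its descriptor is S in 7, R in 9 and S again in 10 because of priority changes only.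
- Assumption: (+)-sparteine and B-allyldiisopinocampheylborane of the (−)-α-pinene series are taken as purchasable. The sense of induction of each chiral reagent is assigned from the established models and stated in the step.
- Assumption: the chain-building stereocentres are set by reagent control of high but not perfect selectivity, so minor diastereomers are expected to be removed at the first crystalline or well-resolved intermediate (19 or 25).
- Peroxide-containing materials (ethereal H2O2 and compounds 24–30) would be handled on small scale behind a shield, below 30 °C, and never concentrated to dryness with heating.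

## Route

Step 1
Reactants: 1 2,4,6-tri(propan-2-yl)benzoic acid; 2 ethanol
Product: 3 ethyl 2,4,6-tri(propan-2-yl)benzoate
Conditions: PPh3, DIAD, THF, 0 °C to rt
Reagents that add atoms: none
Why: Mitsunobu esterification; the carboxylate attacks the alkoxyphosphonium ion of the primary alcohol, so the shielded carbonyl carbon never has to be attacked, and no stereocentre is involved.

Step 2
Reactants: 1 2,4,6-tri(propan-2-yl)benzoic acid; 4 propan-1-ol
Product: 5 propyl 2,4,6-tri(propan-2-yl)benzoate
Conditions: PPh3, DIAD, THF, 0 °C to rt
Reagents that add atoms: none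
Why: Mitsunobu esterification as in step 1.

Step 3
Reactants: 6 2-butyl-4,4,5,5-tetramethyl-1,3,2-dioxaborolane; 3 ethyl 2,4,6-tri(propan-2-yl)benzoate
Product: 7 2-[(2S)-hexan-2-yl]-4,4,5,5-tetramethyl-1,3,2-dioxaborolane
Conditions: s-BuLi, (+)-sparteine, Et2O, −78 °C (lithiation of 3); then 6, −78 °C; then 35 °C
Reagents that add atoms: none
Why: Lithiation–borylation (Hoppe-type asymmetric deprotonation followed by a Matteson-type 1,2-metallate shift): the hindered benzoate gives a configurationally stable α-oxy organolithium that adds to boron with retention, after which the butyl group migrates with inversion as the benzoate leaves. s-BuLi/(+)-sparteine removes the pro-R proton, which after retention and inversion should give C10 as S.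

Step 4
Reactants: 7 2-[(2S)-hexan-2-yl]-4,4,5,5-tetramethyl-1,3,2-dioxaborolane; 8 bromochloromethane; 5 propyl 2,4,6-tri(propan-2-yl)benzoate
Product: 10 4,4,5,5-tetramethyl-2-[(3S,5S)-5-methylnonan-3-yl]-1,3,2-dioxaborolane, via (R)-2-methylhexyl pinacolboronate 9 (not isolated)
Conditions: 8, n-BuLi, Et2O, −78 °C to rt; volatiles evaporated; residue in Et2O added to lithiated 5 (s-BuLi, (+)-sparteine, Et2O, −78 °C); then 35 °C (MgBr2·OEt2 if migration is slow)
Reagents that add atoms: none
Why: Chloromethyllithium, generated by bromine–lithium exchange in the presence of 7, adds to boron, and on warming the secondary alkyl group shifts to the CH2 carbon with loss of chloride and retention at C10, giving 9 (C9–C10 bond). The carbenoid decomposes below the temperature at which the ate complex rearranges, so a second insertion should not occur, and volatile residues are stripped before the second stage. Crude 9 is then captured by the (R)-configured lithiated 5; boron is attached with retention and the primary alkyl group migrates anti-periplanar to the departing benzoate, inverting the carbenoid carbon (C8–C9 bond). The closest known reaction type is the iterative homologation of pinacol boronic esters with lithiated hindered benzoates alternating with chloromethyllithium. No ring is closed. The one new stereocentre, C8, is set by the diamine–lithium complex alone, so the 1,3-syn relation to C10 is simply the use of (+)-sparteine a second time; C10 is too remote to interfere and is carried through the methylene insertion unchanged. The step needs one clean insertion per stage and complete 1,2-migration without reversal of the ate complex; the unhindered primary boronate 9 and the good benzoate leaving group should secure both.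

Step 5
Reactants: 10 4,4,5,5-tetramethyl-2-[(3S,5S)-5-methylnonan-3-yl]-1,3,2-dioxaborolane; 8 bromochloromethane
Product: 11 2-[(2S,4S)-2-ethyl-4-methyloctyl]-4,4,5,5-tetramethyl-1,3,2-dioxaborolane
Conditions: 8, n-BuLi, Et2O, −78 °C to rt
Reagents that add atoms: none
Why: Matteson one-carbon homologation; the secondary alkyl group migrates from boron to CH2 with retention, so C8 is untouched and a primary boronate suited to cross-coupling results (C7–C8 bond).

Step 6
Reactants: 11 2-[(2S,4S)-2-ethyl-4-methyloctyl]-4,4,5,5-tetramethyl-1,3,2-dioxaborolane; 12 2-bromoprop-2-en-1-ol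
Product: 13 2-[(2S,4S)-2-ethyl-4-methyloctyl]prop-2-en-1-ol
Conditions: Pd(OAc)2 (5 mol %), RuPhos (10 mol %), KOH, THF/H2O, 70 °C
Reagents that add atoms: none
Why: B-alkyl Suzuki–Miyaura coupling; the bulky electron-rich biarylphosphine on palladium favours oxidative addition to the bromoalkene, transmetalation of the hydroxide-activated primary boronate and reductive elimination ahead of β-hydride elimination. No stereocentre is touched and the free hydroxyl is tolerated.

Step 7
Reactants: 13 2-[(2S,4S)-2-ethyl-4-methyloctyl]prop-2-en-1-ol
Product: 14 {(2R)-2-[(2S,4S)-2-ethyl-4-methyloctyl]oxiran-2-yl}methanol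
Conditions: Ti(OiPr)4 (10 mol %), D-(−)-diisopropyl tartrate (12 mol %), t-BuOOH, 4 Å molecular sieves, CH2Cl2, −20 °C
Reagents that add atoms: tert-butyl hydroperoxide, CC(C)(C)OO
Why: Sharpless asymmetric epoxidation; the allylic hydroxyl binds titanium, so the tartrate selects the alkene face and the two look-alike methylene arms play no part. D-(−)-tartrate should give the (R)-oxirane, the mirror image of the outcome by which L-(+)-tartrate gives (S)-2-methylglycidol; the catalytic, sieve-dried protocol limits opening of the sensitive 2,2-disubstituted epoxy alcohol.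

Step 8
Reactants: 15 (4R)-4-benzyl-1,3-oxazolidin-2-one; 16 butanoyl chloride
Product: 17 (4R)-4-benzyl-3-butanoyl-1,3-oxazolidin-2-one
Conditions: n-BuLi, THF, −78 °C; then 16
Reagents that add atoms: none
Why: N-acylation of the lithiated oxazolidinone (loading of the Evans auxiliary); the ring stereocentre is not involved.

Step 9
Reactants: 14 {(2R)-2-[(2S,4S)-2-ethyl-4-methyloctyl]oxiran-2-yl}methanol; 17 (4R)-4-benzyl-3-butanoyl-1,3-oxazolidin-2-one
Product: 19 (4R)-4-benzyl-3-[(2S)-2-ethyl-3-{(2R)-2-[(2S,4S)-2-ethyl-4-methyloctyl]oxiran-2-yl}propanoyl]-1,3-oxazolidin-2-one, via epoxy triflate 18 (not isolated)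
Conditions: Tf2O, 2,6-lutidine, CH2Cl2, −78 °C; then sodium enolate of 17 (NaN(SiMe3)2, THF, −78 °C), −78 to −40 °C
Reagents that add atoms: none
Why: Evans asymmetric alkylation; the chelated Z sodium enolate is alkylated on the face away from the benzyl group, so the (4R) auxiliary should set C4 as S (C4–C5 bond). The primary triflate is displaced directly at low temperature, far faster than any attack on the oxirane, so the C6 configuration is carried through.

Step 10
Reactants: 19 (4R)-4-benzyl-3-[(2S)-2-ethyl-3-{(2R)-2-[(2S,4S)-2-ethyl-4-methyloctyl]oxiran-2-yl}propanoyl]-1,3-oxazolidin-2-one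
Product: 20 (2S)-2-ethyl-3-{(2R)-2-[(2S,4S)-2-ethyl-4-methyloctyl]oxiran-2-yl}propan-1-ol
Conditions: LiBH4, MeOH (1 equiv), Et2O, 0 °C
Reagents that add atoms: none
Why: Reductive cleavage of the imide; hydride attacks the exocyclic carbonyl and releases the auxiliary for recovery, while the hindered, unactivated epoxide should not be reduced at 0 °C and the α-centre is not epimerised.

Step 11
Reactants: 20 (2S)-2-ethyl-3-{(2R)-2-[(2S,4S)-2-ethyl-4-methyloctyl]oxiran-2-yl}propan-1-ol
Product: 22 (4R,5S)-5-ethyl-6-{(2R)-2-[(2S,4S)-2-ethyl-4-methyloctyl]oxiran-2-yl}hex-1-en-4-ol, via epoxy aldehyde 21 (not isolated)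
Conditions: Dess–Martin periodinane, pyridine, CH2Cl2, 0 °C; then Ipc2B(allyl) of the (−)-α-pinene series, Et2O, −78 °C; NaBO3·4H2O, THF/H2O
Reagents that add atoms: B-allyldiisopinocampheylborane ((−)-α-pinene series), C=CCB(C1CC2CC(C1C)C2(C)C)C1CC2CC(C1C)C2(C)C
Why: Buffered Dess–Martin oxidation gives the α-branched aldehyde, used crude to avoid epimerisation; Brown allylboration then proceeds through a chair Zimmerman–Traxler transition state in which the isopinocampheyl groups choose the aldehyde face (C2–C3 bond). The (−)-α-pinene series, which turns benzaldehyde into the (R)-carbinol, should give the (4R)-alcohol whatever the neighbouring centre; all operations are non-acidic because the γ,δ-epoxy alcohol cyclises under acid.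

Step 12
Reactants: 22 (4R,5S)-5-ethyl-6-{(2R)-2-[(2S,4S)-2-ethyl-4-methyloctyl]oxiran-2-yl}hex-1-en-4-ol
Product: 23 (4R,5S)-5-ethyl-6-{(2R)-2-[(2S,4S)-2-ethyl-4-methyloctyl]oxiran-2-yl}hex-1-en-4-yl methanesulfonate
Conditions: MsCl, Et3N, CH2Cl2, 0 °C
Reagents that add atoms: methanesulfonyl chloride, CS(=O)(=O)Cl
Why: O-sulfonylation through the sulfene under basic conditions; the C–O bond is not broken, so C3 keeps its R configuration, and capping the hydroxyl removes the internal nucleophile that would otherwise attack the epoxide.

Step 13
Reactants: 23 (4R,5S)-5-ethyl-6-{(2R)-2-[(2S,4S)-2-ethyl-4-methyloctyl]oxiran-2-yl}hex-1-en-4-yl methanesulfonate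
Product: 24 (2S,4S,5R)-4-ethyl-2-[(2S,4S)-2-ethyl-4-methyloctyl]-2-hydroperoxy-1-hydroxyoct-7-en-5-yl methanesulfonate
Conditions: H2O2 (dry, in Et2O), H3PMo12O40 (2 mol %), Et2O, 20 °C
Reagents that add atoms: hydrogen peroxide, OO
Why: Molybdenum-catalysed perhydrolysis of an epoxide; the heteropoly acid activates the oxirane and hydrogen peroxide attacks the tertiary carbon from the rear, which should give the tertiary hydroperoxide with inversion at C6 and release the CH2OH group. The mesylate and the terminal alkene are inert under these conditions.

Step 14
Reactants: 24 (2S,4S,5R)-4-ethyl-2-[(2S,4S)-2-ethyl-4-methyloctyl]-2-hydroperoxy-1-hydroxyoct-7-en-5-yl methanesulfonate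
Product: 25 {(3S,5S,6S)-5-ethyl-3-[(2S,4S)-2-ethyl-4-methyloctyl]-6-(prop-2-en-1-yl)-1,2-dioxan-3-yl}methanol
Conditions: CsOH·H2O (1.1 equiv), DMF, 0 °C
Reagents that add atoms: none
Why: Intramolecular alkylation of a hydroperoxide (6-exo-tet); one equivalent of base ionises only the hydroperoxide (pKa about 13, against about 16 for the alcohol), and the peroxide anion displaces the mesylate with inversion at C3. This places the allyl group cis to the C4 ethyl group and closes the 1,2-dioxane.

Step 15
Reactants: 25 {(3S,5S,6S)-5-ethyl-3-[(2S,4S)-2-ethyl-4-methyloctyl]-6-(prop-2-en-1-yl)-1,2-dioxan-3-yl}methanol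
Product: 27 2-{(3S,4S,6S)-4-ethyl-6-[(2S,4S)-2-ethyl-4-methyloctyl]-6-(hydroxymethyl)-1,2-dioxan-3-yl}acetic acid, via peroxy aldehyde 26 (not isolated)
Conditions: O3, CH2Cl2, −78 °C; Me2S; then NaClO2, NaH2PO4, 2-methylbut-2-ene, t-BuOH/H2O, 0 °C
Reagents that add atoms: ozone, [O-][O+]=O; sodium chlorite, [Na+].[O-]Cl=O
Why: Ozonolysis with dimethyl sulfide work-up (which does not reduce dialkyl peroxides) followed at once by Pinnick oxidation at about pH 4, so the β-peroxy aldehyde never meets base and cannot undergo retro-oxa-Michael cleavage. Chlorite leaves the primary alcohol and the O–O bond alone.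

Step 16
Reactants: 27 2-{(3S,4S,6S)-4-ethyl-6-[(2S,4S)-2-ethyl-4-methyloctyl]-6-(hydroxymethyl)-1,2-dioxan-3-yl}acetic acid
Product: 29 2-{(3S,4S,6S)-6-ethenyl-4-ethyl-6-[(2S,4S)-2-ethyl-4-methyloctyl]-1,2-dioxan-3-yl}acetic acid, via formyl dioxane acid 28 (not isolated)
Conditions: Dess–Martin periodinane, CH2Cl2, 0 °C to rt; then Ph3P=CH2 (from Ph3PCH3Br, KN(SiMe3)2; 3.5 equiv), THF, −78 to 0 °C
Reagents that add atoms: methyltriphenylphosphonium bromide, C[P+](c1ccccc1)(c1ccccc1)c1ccccc1.[Br-]
Why: Dess–Martin oxidation gives a non-enolisable α-peroxy aldehyde, and Wittig methylenation then adds the second carbon of the future ethyl group. The first equivalent of ylide is consumed by the carboxylic acid, and oxaphosphetane formation at the aldehyde should be faster than attack on the hindered O–O bond at low temperature.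

Step 17
Reactants: 29 2-{(3S,4S,6S)-6-ethenyl-4-ethyl-6-[(2S,4S)-2-ethyl-4-methyloctyl]-1,2-dioxan-3-yl}acetic acid
Product: 30 2-{(3S,4S,6S)-4,6-diethyl-6-[(2S,4S)-2-ethyl-4-methyloctyl]-1,2-dioxan-3-yl}acetic acid
Conditions: KO2CN=NCO2K, AcOH, MeOH, 0 °C to rt
Reagents that add atoms: none
Why: Diimide reduction; diazene formed by decarboxylation of azodicarboxylic acid transfers two hydrogens to the unhindered vinyl group in a concerted syn fashion and leaves the O–O bond intact, which catalytic hydrogenation would not.

## Compound list

1 | 2,4,6-tri(propan-2-yl)benzoic acid | CC(C)c1cc(C(C)C)c(C(=O)O)c(C(C)C)c1 | starting material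
2 | ethanol | CCO | starting material
3 | ethyl 2,4,6-tri(propan-2-yl)benzoate | CCOC(=O)c1c(C(C)C)cc(C(C)C)cc1C(C)C | intermediate
4 | propan-1-ol | CCCO | starting material
5 | propyl 2,4,6-tri(propan-2-yl)benzoate | CCCOC(=O)c1c(C(C)C)cc(C(C)C)cc1C(C)C | intermediate
6 | 2-butyl-4,4,5,5-tetramethyl-1,3,2-dioxaborolane | CCCCB1OC(C)(C)C(C)(C)O1 | starting material
7 | 2-[(2S)-hexan-2-yl]-4,4,5,5-tetramethyl-1,3,2-dioxaborolane | CCCC[C@H](C)B1OC(C)(C)C(C)(C)O1 | intermediate
8 | bromochloromethane | ClCBr | starting material
9 | 4,4,5,5-tetramethyl-2-[(2R)-2-methylhexyl]-1,3,2-dioxaborolane | CCCC[C@H](C)CB1OC(C)(C)C(C)(C)O1 | intermediate (not isolated)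
10 | 4,4,5,5-tetramethyl-2-[(3S,5S)-5-methylnonan-3-yl]-1,3,2-dioxaborolane | CCCC[C@H](C)C[C@H](CC)B1OC(C)(C)C(C)(C)O1 | intermediate
11 | 2-[(2S,4S)-2-ethyl-4-methyloctyl]-4,4,5,5-tetramethyl-1,3,2-dioxaborolane | CCCC[C@H](C)C[C@H](CC)CB1OC(C)(C)C(C)(C)O1 | intermediate
12 | 2-bromoprop-2-en-1-ol | OCC(Br)=C | starting material
13 | 2-[(2S,4S)-2-ethyl-4-methyloctyl]prop-2-en-1-ol | CCCC[C@H](C)C[C@H](CC)CC(=C)CO | intermediate
14 | {(2R)-2-[(2S,4S)-2-ethyl-4-methyloctyl]oxiran-2-yl}methanol | CCCC[C@H](C)C[C@H](CC)C[C@]1(CO1)CO | intermediate
15 | (4R)-4-benzyl-1,3-oxazolidin-2-one | O=C1N[C@H](Cc2ccccc2)CO1 | starting material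
16 | butanoyl chloride | CCCC(=O)Cl | starting material
17 | (4R)-4-benzyl-3-butanoyl-1,3-oxazolidin-2-one | CCCC(=O)N1[C@H](Cc2ccccc2)COC1=O | intermediate
18 | {(2S)-2-[(2S,4S)-2-ethyl-4-methyloctyl]oxiran-2-yl}methyl trifluoromethanesulfonate | CCCC[C@H](C)C[C@H](CC)C[C@]1(CO1)COS(=O)(=O)C(F)(F)F | intermediate (not isolated)
19 | (4R)-4-benzyl-3-[(2S)-2-ethyl-3-{(2R)-2-[(2S,4S)-2-ethyl-4-methyloctyl]oxiran-2-yl}propanoyl]-1,3-oxazolidin-2-one | CCCC[C@H](C)C[C@H](CC)C[C@]1(CO1)C[C@H](CC)C(=O)N2[C@H](Cc3ccccc3)COC2=O | intermediate
20 | (2S)-2-ethyl-3-{(2R)-2-[(2S,4S)-2-ethyl-4-methyloctyl]oxiran-2-yl}propan-1-ol | CCCC[C@H](C)C[C@H](CC)C[C@]1(CO1)C[C@H](CC)CO | intermediate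
21 | (2S)-2-ethyl-3-{(2R)-2-[(2S,4S)-2-ethyl-4-methyloctyl]oxiran-2-yl}propanal | CCCC[C@H](C)C[C@H](CC)C[C@]1(CO1)C[C@H](CC)C=O | intermediate (not isolated)
22 | (4R,5S)-5-ethyl-6-{(2R)-2-[(2S,4S)-2-ethyl-4-methyloctyl]oxiran-2-yl}hex-1-en-4-ol | CCCC[C@H](C)C[C@H](CC)C[C@]1(CO1)C[C@H](CC)[C@@H](CC=C)O | intermediate
23 | (4R,5S)-5-ethyl-6-{(2R)-2-[(2S,4S)-2-ethyl-4-methyloctyl]oxiran-2-yl}hex-1-en-4-yl methanesulfonate | CCCC[C@H](C)C[C@H](CC)C[C@]1(CO1)C[C@H](CC)[C@@H](CC=C)OS(C)(=O)=O | intermediate
24 | (2S,4S,5R)-4-ethyl-2-[(2S,4S)-2-ethyl-4-methyloctyl]-2-hydroperoxy-1-hydroxyoct-7-en-5-yl methanesulfonate | CCCC[C@H](C)C[C@H](CC)C[C@@](OO)(CO)C[C@H](CC)[C@@H](CC=C)OS(C)(=O)=O | intermediate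
25 | {(3S,5S,6S)-5-ethyl-3-[(2S,4S)-2-ethyl-4-methyloctyl]-6-(prop-2-en-1-yl)-1,2-dioxan-3-yl}methanol | CCCC[C@H](C)C[C@H](CC)C[C@@]1(CO)C[C@H](CC)[C@H](CC=C)OO1 | intermediate
26 | 2-{(3S,4S,6S)-4-ethyl-6-[(2S,4S)-2-ethyl-4-methyloctyl]-6-(hydroxymethyl)-1,2-dioxan-3-yl}acetaldehyde | CCCC[C@H](C)C[C@H](CC)C[C@@]1(CO)C[C@H](CC)[C@H](CC=O)OO1 | intermediate (not isolated)
27 | 2-{(3S,4S,6S)-4-ethyl-6-[(2S,4S)-2-ethyl-4-methyloctyl]-6-(hydroxymethyl)-1,2-dioxan-3-yl}acetic acid | CCCC[C@H](C)C[C@H](CC)C[C@@]1(CO)C[C@H](CC)[C@H](CC(=O)O)OO1 | intermediate
28 | 2-{(3S,4S,6S)-4-ethyl-6-[(2S,4S)-2-ethyl-4-methyloctyl]-6-formyl-1,2-dioxan-3-yl}acetic acid | CCCC[C@H](C)C[C@H](CC)C[C@@]1(C=O)C[C@H](CC)[C@H](CC(=O)O)OO1 | intermediate (not isolated)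
29 | 2-{(3S,4S,6S)-6-ethenyl-4-ethyl-6-[(2S,4S)-2-ethyl-4-methyloctyl]-1,2-dioxan-3-yl}acetic acid | CCCC[C@H](C)C[C@H](CC)C[C@@]1(C=C)C[C@H](CC)[C@H](CC(=O)O)OO1 | intermediate
30 | 2-{(3S,4S,6S)-4,6-diethyl-6-[(2S,4S)-2-ethyl-4-methyloctyl]-1,2-dioxan-3-yl}acetic acid | CCCC[C@H](C)C[C@H](CC)C[C@@]1(CC)C[C@H](CC)[C@H](CC(=O)O)OO1 | target

## Step count and least certain steps

Total step count: 17. Longest linear sequence: 15 steps (steps 1, 3 to 7 and 9 to 17; steps 2 and 8 are side branches). No protecting group is used.

**Step 4 (key step).** Carry-over from the first insertion (residual bromochloromethane, 1-bromobutane, lithium halides) may quench or perturb the lithiated benzoate. Incomplete reagent control in the deprotonation would also erode the configuration at C8 and produce a 1,3-anti diastereomer that is not expected to separate from 10 on silica. The fallback sets out from 7 and 5 and comes back at 10. The two insertions are run as separate operations with purification of 9. The chiral carbenoid is not made by in situ deprotonation but released from a stored precursor: 5 is lithiated with s-BuLi/(+)-sparteine and trapped with Me3SnCl to give (1R)-1-(trimethylstannyl)propyl 2,4,6-tri(propan-2-yl)benzoate F1. F1 is brought to full enantiopurity by recrystallisation or preparative chiral chromatography; tin–lithium exchange (n-BuLi, Et2O, −78 °C, retention) then regenerates the lithiated ester, which is combined with pure 9 and warmed to give 10.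

**Step 6.** Transmetalation of the β-branched primary pinacol boronate may be slow, so that protodeboronation, β-hydride elimination or decomposition of the bromoalkene takes over. The fallback sets out from 11 and comes back at 13, replacing the cross-coupling by enolate chemistry. Oxidation (NaOH, H2O2) gives (2S,4S)-2-ethyl-4-methyloctan-1-ol F2. Iodination (I2, PPh3, imidazole) gives (2S,4S)-2-ethyl-1-iodo-4-methyloctane F3. Alkylation of diethyl malonate (NaH, DMF) gives diethyl 2-[(2S,4S)-2-ethyl-4-methyloctyl]propanedioate F4. Reduction of the sodium enolate of F4 with LiAlH4 (elimination–reduction to the 2-substituted allylic alcohol) gives 13.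

**Step 9.** C-alkylation of the thermally labile sodium imide enolate may be too slow with a neopentyl-like triflate, so that enolate decomposition and triflate degradation win. Any attack at the oxirane CH2 followed by reclosure would scramble the C6 configuration. The fallback sets out from 14 (through 18) and comes back at 21, using a more nucleophilic aza-enolate that reacts at −100 °C and delivers the aldehyde directly. Butanal and (S)-1-amino-2-(methoxymethyl)pyrrolidine give (E)-N-[(2S)-2-(methoxymethyl)pyrrolidin-1-yl]butan-1-imine F5. Deprotonation of F5 with LDA and alkylation with 18 should give (E)-(2S)-2-ethyl-3-{(2R)-2-[(2S,4S)-2-ethyl-4-methyloctyl]oxiran-2-yl}-N-[(2S)-2-(methoxymethyl)pyrrolidin-1-yl]propan-1-imine F6, the (S) auxiliary being the one expected to give C4 as S. Ozonolysis of the C=N bond (CH2Cl2, −78 °C) releases 21, which enters the allylation of step 11.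

**Step 13 (together with the closure in step 14).** Partial ionisation at C6 during the intermolecular perhydrolysis would erode the stereospecific inversion, and attack at the primary carbon is the regiochemical risk. In step 14, base-induced fragmentation of the β-hydroxy hydroperoxide or elimination of the mesylate may compete with ring closure. The fallback sets out from 22 and comes back at 25, reversing the order of the two C–O bond formations so that the tertiary bond is made intramolecularly.
- 22 is converted (Tf2O, 2,6-lutidine, −78 °C) into (4R,5S)-5-ethyl-6-{(2R)-2-[(2S,4S)-2-ethyl-4-methyloctyl]oxiran-2-yl}hex-1-en-4-yl trifluoromethanesulfonate F7.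
- F7 is displaced with inversion by the potassium salt of oxan-2-yl hydroperoxide (KOt-Bu, THF, 0 °C) to give 2-{[(4S,5S)-5-ethyl-6-{(2R)-2-[(2S,4S)-2-ethyl-4-methyloctyl]oxiran-2-yl}hex-1-en-4-yl]peroxy}oxane F8.
- Mild acid (camphorsulfonic acid, CH2Cl2 with a little MeOH) removes the acetal, and the liberated (4S,5S)-5-ethyl-6-{(2R)-2-[(2S,4S)-2-ethyl-4-methyloctyl]oxiran-2-yl}hex-1-en-4-yl hydroperoxide F9 opens the epoxide at C6 in the same flask to give 25.

**Step 16.** Attack of the ylide, or of phosphine formed from it, on the O–O bond and base-induced fragmentation of the α-peroxy aldehyde may compete with methylenation; the carboxylate also consumes ylide and lowers solubility. The fallback sets out from 27 (through 28) and comes back at 29, using a silicon-based two-stage olefination without any phosphorus reagent. Addition of Me3SiCH2MgCl in the presence of CeCl3 (THF, −78 °C) to 28 gives 2-{(3S,4S,6S)-4-ethyl-6-[(2S,4S)-2-ethyl-4-methyloctyl]-6-[1-hydroxy-2-(trimethylsilyl)ethyl]-1,2-dioxan-3-yl}acetic acid F10 as a mixture of carbinol epimers. Acid-promoted Peterson elimination (HF·pyridine, THF), which the peroxide tolerates, gives 29.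

## Further compounds

F1 | step 4 | (1R)-1-(trimethylstannyl)propyl 2,4,6-tri(propan-2-yl)benzoate | CC[C@@H]([Sn](C)(C)C)OC(=O)c1c(C(C)C)cc(C(C)C)cc1C(C)C
F2 | step 6 | (2S,4S)-2-ethyl-4-methyloctan-1-ol | CCCC[C@H](C)C[C@H](CC)CO
F3 | step 6 | (2S,4S)-2-ethyl-1-iodo-4-methyloctane | CCCC[C@H](C)C[C@H](CC)CI
F4 | step 6 | diethyl 2-[(2S,4S)-2-ethyl-4-methyloctyl]propanedioate | CCCC[C@H](C)C[C@H](CC)CC(C(=O)OCC)C(=O)OCC
F5 | step 9 | (E)-N-[(2S)-2-(methoxymethyl)pyrrolidin-1-yl]butan-1-imine | CCC/C=N/N1CCC[C@H]1COC
F6 | step 9 | (E)-(2S)-2-ethyl-3-{(2R)-2-[(2S,4S)-2-ethyl-4-methyloctyl]oxiran-2-yl}-N-[(2S)-2-(methoxymethyl)pyrrolidin-1-yl]propan-1-imine | CCCC[C@H](C)C[C@H](CC)C[C@]1(CO1)C[C@H](CC)/C=N/N2CCC[C@H]2COC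
F7 | step 13 | (4R,5S)-5-ethyl-6-{(2R)-2-[(2S,4S)-2-ethyl-4-methyloctyl]oxiran-2-yl}hex-1-en-4-yl trifluoromethanesulfonate | CCCC[C@H](C)C[C@H](CC)C[C@]1(CO1)C[C@H](CC)[C@@H](CC=C)OS(=O)(=O)C(F)(F)F
F8 | step 13 | 2-{[(4S,5S)-5-ethyl-6-{(2R)-2-[(2S,4S)-2-ethyl-4-methyloctyl]oxiran-2-yl}hex-1-en-4-yl]peroxy}oxane (both acetal epimers) | CCCC[C@H](C)C[C@H](CC)C[C@]1(CO1)C[C@H](CC)[C@H](CC=C)OOC2CCCCO2
F9 | step 13 | (4S,5S)-5-ethyl-6-{(2R)-2-[(2S,4S)-2-ethyl-4-methyloctyl]oxiran-2-yl}hex-1-en-4-yl hydroperoxide | CCCC[C@H](C)C[C@H](CC)C[C@]1(CO1)C[C@H](CC)[C@H](CC=C)OO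
F10 | step 16 | 2-{(3S,4S,6S)-4-ethyl-6-[(2S,4S)-2-ethyl-4-methyloctyl]-6-[1-hydroxy-2-(trimethylsilyl)ethyl]-1,2-dioxan-3-yl}acetic acid (both carbinol epimers) | CCCC[C@H](C)C[C@H](CC)C[C@@]1(C(O)C[Si](C)(C)C)C[C@H](CC)[C@H](CC(=O)O)OO1
A1 | alternative 1 | cis-3,6-diethylcyclohept-4-en-1-one (meso, 3R,6S) | O=C1C[C@H](CC)C=C[C@H](CC)C1
A2 | alternative 1 | (3E,5E)-octa-3,5-diene | CC/C=C/C=C/CC
A3 | alternative 1 | 3-bromo-2-methoxyprop-1-ene | COC(=C)CBr
A4 | alternative 2 | {(3S,5S,6S)-6-[2-(tert-butyldiphenylsilyloxy)ethyl]-5-ethyl-3-[(2S,4S)-2-ethyl-4-methyloctyl]-1,2-dioxan-3-yl}methanol | CCCC[C@H](C)C[C@H](CC)C[C@@]1(CO)C[C@H](CC)[C@H](CCO[Si](c2ccccc2)(c2ccccc2)C(C)(C)C)OO1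
A5 | alternative 2 | tert-butyl{[(3S,4S)-4-ethyl-5-{(2R)-2-[(2S,4S)-2-ethyl-4-methyloctyl]oxiran-2-yl}-3-hydroperoxypentyl]oxy}diphenylsilane | CCCC[C@H](C)C[C@H](CC)C[C@]1(CO1)C[C@H](CC)[C@H](CCO[Si](c2ccccc2)(c3ccccc3)C(C)(C)C)OO
A6 | alternative 3 | (1S,4R,8S)-8-ethyl-1-[(2S,4S)-2-ethyl-4-methyloctyl]-2,3-dioxabicyclo[2.2.2]oct-5-ene | CCCC[C@H](C)C[C@H](CC)C[C@@]1(C=C2)C[C@H](CC)[C@H]2OO1
A7 | alternative 3 | (5S)-5-ethyl-1-[(2S,4S)-2-ethyl-4-methyloctyl]cyclohexa-1,3-diene | CCCC[C@H](C)C[C@H](CC)CC1=CC=C[C@@H](CC)C1
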